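- If X can fall out of its round into L, more J can raise the rate of making Z in two ways: it reloads X sooner, and it keeps more X alive. In the round, X takes J to give Q, Q binds D reversibly to give G, and G gives back X and Z. X can also take D to give L.

in all of them: X 17 mol%

| charge | D | J | remark |
|---|---|---|---|
| grey | 13 mM | 1.5 equiv | run made earlier |
| violet | 52 mM | 1.5 equiv | run made earlier |
| flask | 26 mM | 1.50 equiv |  |

| run | time / min | Z / % |
|---|---|---|
| grey | 0.250 | 0.9 |
| grey | 0.833 | 4.9 |
| grey | 1.33 | 10.5 |
| grey | 2.00 | 16.5 |
| grey | 3.00 | 24.3 |
| violet | 0.667 | 12.1 |
| violet | 1.33 | 23.0 |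
| violet | 2.00 | 32.3 |
| violet | 2.50 | 37.3 |
| violet | 3.00 | 42.8 |

(scatter of a reading: 0.3 percentage points)

- apparent order in J when 50% of the D are converted (percent change of the rate of making Z for one percent more J charged)

- reactions considered so far: J + X -> Q; D + Q <-> G; G -> X + Z; D + X -> L
- what is bound to the catalyst counts as converted

- I begin with the main step alone, taking J + X as the whole round of the flask. If each converted D took one J, J charged would stand to J left as 1.50 at 50% conversion, and that would be the order.
- Next I add the release of Z from G. Rate per X reads 0.663 min⁻¹ in the grey run and 1.07 min⁻¹ in the violet run. On logarithms that is a slope of 0.344. D and J differ together between these runs, so treating this slope as the local order in J is my assumption; with it, the order in my reckoning falls to 0.515.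
- Then I add L. In the violet run the rate per X falls to 0.618 min⁻¹ over 1.85 rounds. Charging that whole fall to L gives the life of X, the rounds over which its rate falls by a factor e, 3.39; this is a partition ratio.
- J and D compete for X, so I let life go with J over D; the flask has the same equivalents as the violet run. I guess 0.5 D per X is held in G or L, so I count 2.44 rounds for the flask at 50% conversion. One percent more life then adds 0.720 percent to the surviving X.
- My reckoning is 1.24. The forecast says 0.8, lower than mine, and counts L in the words “Faster capture of X also reduces loss to L”.
- The flask gives 1.4, more than my reckoning.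

    J + X → Q (k = 2.16 M⁻¹ s⁻¹)
    D + Q ⇌ G (K = 248 M⁻¹, k = 3.90 M⁻¹ s⁻¹)
    G → X + Z (k = 0.0459 s⁻¹)
    D + X → L (k = 0.841 M⁻¹ s⁻¹)

- At the start of the flask, X goes to Q 3.9 times as fast as to L, beside the life of 3.39 read from the violet run. By 5.00 min the flask has made 2.73 rounds, so life gives 44.7% of the catalyst outside L, and the flask holds 33.9%. Between the last two rate windows of the grey run, Z advances 0.406 rounds, so life gives a rate ratio of 0.887, and the grey readings give 0.871.

The earlier runs and the new flask are simulated for an exercise; scatter was added.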